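## Retrosynthetic overview

- Target 18 comes from dihydroxy acid 16 by acetylation of the primary 18-OH; 16 comes from hydroxy ketone 13 by Horner–Wadsworth–Emmons extension (C14–C15).
- 13 comes from the acyclic (R)-epoxy dienone 11 in one cationic cascade. The 1,1-disubstituted oxirane opens at its quaternary carbon (this becomes C4, its CH2O arm becomes C18), ring A closes (C4–C5), ring B closes (C9–C10), and the C13 ketone oxygen traps the C8 cation (8α-O; a temporary pyran ring, hydrolysed in the work-up).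
- 11 comes from (5E,9E)-farnesylacetone 5 by terminal allylic oxidation, Sharpless epoxidation (sets C4), hydride opening to a 1,2-diol and re-closure to the terminal oxirane; 5 comes from (2E,6E)-farnesol and ethyl acetoacetate.
- Ring order: rings A and B form together in step 8; no ring is made before or after.

Assumption: compounds 8, 9 and 10 are carried as epimer mixtures at the remote carbinol carbon (left unspecified in their SMILES), because step 7 returns that carbon to the ketone; 4 is racemic at its α-carbon, which is lost on decarboxylation.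

## Route

Step 1
Reactants: 1 (2E,6E)-farnesol
Product: 2 (2E,6E)-farnesyl bromide
Conditions: PBr3 (0.4 equiv), Et2O, −10 → 0 °C; used crude
Reagents that add atoms: phosphorus tribromide, BrP(Br)Br
Why: Bromination of a primary allylic alcohol through its phosphite ester (SN2 displacement by bromide) at low temperature leaves both E double bonds untouched; no stereocentre is formed.

Step 2
Reactants: 2 (2E,6E)-farnesyl bromide; 3 ethyl acetoacetate
Product: 5 (5E,9E)-farnesylacetone, via farnesylated acetoacetic ester 4 (not isolated)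
Conditions: NaOEt (1.0 equiv), 3 (1.5 equiv), EtOH, 0 °C → rt; then 10% aq. NaOH, 60 °C; then HCl to pH 4, 50 °C
Reagents that add atoms: ethyl acetoacetate (3), CCOC(=O)CC(C)=O
Why: Acetoacetic ester synthesis: the soft sodium enolate displaces the primary allylic bromide at the α-carbon without changing alkene geometry, and saponification followed by decarboxylation of the β-keto acid leaves the methyl ketone.

Step 3
Reactants: 5 (5E,9E)-farnesylacetone
Product: 6 (5E,9E,13E)-15-hydroxy-6,10,14-trimethylpentadeca-5,9,13-trien-2-one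
Conditions: SeO2 (0.3 equiv), t-BuOOH (3 equiv), salicylic acid (0.1 equiv), CH2Cl2, 0 °C → rt; stop near half conversion and recycle 5
Reagents that add atoms: tert-butyl hydroperoxide, CC(C)(C)OO (terminal oxidant; the oxygen atom is passed on through SeO2, O=[Se]=O)
Why: Catalytic SeO2 allylic oxidation (ene reaction, then [2,3]-sigmatropic shift) prefers the terminal isopropylidene group and oxidises its E-methyl, which fixes the E geometry of the new allylic alcohol; no stereocentre is formed.

Step 4
Reactants: 6 (5E,9E,13E)-15-hydroxy-6,10,14-trimethylpentadeca-5,9,13-trien-2-one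
Product: 7 (5E,9E)-12-[(2S,3S)-3-(hydroxymethyl)-3-methyloxiran-2-yl]-6,10-dimethyldodeca-5,9-dien-2-one
Conditions: Ti(OiPr)4 (10 mol%), L-(+)-diethyl tartrate (12 mol%), anhydrous t-BuOOH (2 equiv), 4 Å molecular sieves, CH2Cl2, −20 °C
Reagents that add atoms: tert-butyl hydroperoxide, CC(C)(C)OO
Why: Katsuki–Sharpless asymmetric epoxidation acts only on the allylic alcohol, and L-(+)-tartrate gives the (2S,3S)-epoxy alcohol (typically above 90% ee for E-trisubstituted allylic alcohols), which sets the future C4.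

Step 5
Reactants: 7 (5E,9E)-12-[(2S,3S)-3-(hydroxymethyl)-3-methyloxiran-2-yl]-6,10-dimethyldodeca-5,9-dien-2-one
Product: 8 (2R,6E,10E)-2,6,10-trimethylpentadeca-6,10-diene-1,2,14-triol
Conditions: LiAlH4 (2 equiv), THF, 0 °C → rt; aqueous work-up
Reagents that add atoms: none
Why: Hydride opens the trisubstituted epoxide by SN2 attack at the secondary carbon because the quaternary carbon is blocked, so the tertiary C–O bond is untouched and the (R)-tertiary carbinol results; the ketone is reduced at the same time and is restored in step 7.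

Step 6
Reactants: 8 (2R,6E,10E)-2,6,10-trimethylpentadeca-6,10-diene-1,2,14-triol
Product: 10 (5E,9E)-6,10-dimethyl-13-[(2R)-2-methyloxiran-2-yl]trideca-5,9-dien-2-ol, via primary tosylate 9 (not isolated)
Conditions: TsCl (1.05 equiv), Et3N (1.2 equiv), Bu2SnO (2 mol%), CH2Cl2, 0 °C → rt; then K2CO3 (3 equiv), MeOH, rt
Reagents that add atoms: p-toluenesulfonyl chloride, Cc1ccc(cc1)S(Cl)(=O)=O (its atoms are carried by intermediate 9 only; product 10 keeps none of them)
Why: Tin-catalysed sulfonylation picks the primary hydroxyl of the 1,2-diol, and the tertiary alkoxide then closes the oxirane by intramolecular Williamson displacement at the primary carbon, so the quaternary centre keeps its configuration (R).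

Step 7
Reactants: 10 (5E,9E)-6,10-dimethyl-13-[(2R)-2-methyloxiran-2-yl]trideca-5,9-dien-2-ol
Product: 11 (5E,9E)-6,10-dimethyl-13-[(2R)-2-methyloxiran-2-yl]trideca-5,9-dien-2-one
Conditions: Pr4N[RuO4] (5 mol%), N-methylmorpholine N-oxide (1.5 equiv), 4 Å molecular sieves, CH2Cl2, rt
Reagents that add atoms: none
Why: Ley–Griffith oxidation is neutral and selective for the secondary alcohol, so the acid-labile 2,2-disubstituted epoxide and the alkenes survive, and the carbinol epimers converge to one ketone.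

Step 8
Reactants: 11 (5E,9E)-6,10-dimethyl-13-[(2R)-2-methyloxiran-2-yl]trideca-5,9-dien-2-one
Product: 13 8α,18-dihydroxy-14,15-dinorlabdan-13-one, via tricyclic enol ether 12 (not isolated)
Conditions: MeAlCl2 (2.5 equiv), CH2Cl2, −94 → −78 °C; then 1 M HCl, THF, 0 °C → rt
Reagents that add atoms: water, O
Why: Proposed new method: MeAlCl2 activates the (R)-2,2-disubstituted oxirane and the C5=C10 alkene attacks its quaternary carbon from the rear (SN2-like opening with inversion, so this carbon becomes C4 and its CH2–O arm becomes C18, placed equatorial in the chair because CH2OAl is bulkier than CH3); the chair–chair antiperiplanar cascade across the two E-alkenes then sets 5α-H, 10β-CH3 and 9α-H, and the ketone oxygen captures the C8 cation equatorially (8α-O) to give an oxocarbenium ion that loses a proton to enol ether 12, which aqueous acid hydrolyses to 13; the closest known reaction types are the Lewis-acid epoxide-initiated cation–olefin polycyclisation of trisubstituted epoxy polyenes and the acid-promoted, ketone-terminated cyclisation of farnesylacetone to sclareol oxide.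

Step 9
Reactants: 13 8α,18-dihydroxy-14,15-dinorlabdan-13-one; 14 triethyl phosphonoacetate
Product: 16 (13E)-8α,18-dihydroxylabd-13-en-15-oic acid, via ethyl ester 15 (not isolated)
Conditions: NaH (4 equiv), 14 (4 equiv), THF, 0 → 60 °C; then KOH, EtOH/H2O, 70 °C; then 1 M HCl to pH 3 at 0 °C; chromatography to remove the 13Z acid
Reagents that add atoms: triethyl phosphonoacetate (14), CCOC(=O)CP(=O)(OCC)OCC; potassium hydroxide, [K+].[OH-] (one carboxyl oxygen)
Why: Horner–Wadsworth–Emmons olefination of the unhindered methyl ketone gives mainly the thermodynamically preferred E-enoate (expected about 4–6:1), the ring stereocentres are untouched, and hydroxide then cleaves the ethyl ester.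

Step 10
Reactants: 16 (13E)-8α,18-dihydroxylabd-13-en-15-oic acid; 17 acetic anhydride
Product: 18 (13E)-18-acetoxy-8α-hydroxylabd-13-en-15-oic acid (CNP0077667.1)
Conditions: Ac2O (3 equiv), pyridine, 0 °C → rt; then aq. NaHCO3/THF; then citric acid to pH 4
Reagents that add atoms: acetic anhydride (17), CC(=O)OC(C)=O
Why: Acetylation with Ac2O/pyridine (no acyl-transfer catalyst) esterifies only the primary 18-OH; the hindered tertiary 8-OH does not react and any mixed anhydride at C15 is hydrolysed in the bicarbonate work-up.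

## Compound list

1 | (2E,6E)-farnesol | CC(C)=CCC/C(C)=C/CC/C(C)=C/CO | starting material
2 | (2E,6E)-farnesyl bromide | CC(C)=CCC/C(C)=C/CC/C(C)=C/CBr | intermediate
3 | ethyl acetoacetate | CCOC(=O)CC(C)=O | starting material
4 | ethyl (4E,8E)-2-acetyl-5,9,13-trimethyltetradeca-4,8,12-trienoate (racemic) | CCOC(=O)C(C(C)=O)C/C=C(C)/CC/C=C(C)/CCC=C(C)C | intermediate (not isolated)
5 | (5E,9E)-farnesylacetone, (5E,9E)-6,10,14-trimethylpentadeca-5,9,13-trien-2-one | CC(C)=CCC/C(C)=C/CC/C(C)=C/CCC(C)=O | intermediate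
6 | (5E,9E,13E)-15-hydroxy-6,10,14-trimethylpentadeca-5,9,13-trien-2-one | OC/C(C)=C/CC/C(C)=C/CC/C(C)=C/CCC(C)=O | intermediate
7 | (5E,9E)-12-[(2S,3S)-3-(hydroxymethyl)-3-methyloxiran-2-yl]-6,10-dimethyldodeca-5,9-dien-2-one | OC[C@]1(C)O[C@H]1CC/C(C)=C/CC/C(C)=C/CCC(C)=O | intermediate
8 | (2R,6E,10E)-2,6,10-trimethylpentadeca-6,10-diene-1,2,14-triol (C14 epimers) | OC[C@](C)(O)CCC/C(C)=C/CC/C(C)=C/CCC(C)O | intermediate
9 | 1-O-tosylate of 8 | Cc1ccc(cc1)S(=O)(=O)OC[C@](C)(O)CCC/C(C)=C/CC/C(C)=C/CCC(C)O | intermediate (not isolated)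
10 | (5E,9E)-6,10-dimethyl-13-[(2R)-2-methyloxiran-2-yl]trideca-5,9-dien-2-ol (C2 epimers) | C[C@]1(CO1)CCC/C(C)=C/CC/C(C)=C/CCC(C)O | intermediate
11 | (5E,9E)-6,10-dimethyl-13-[(2R)-2-methyloxiran-2-yl]trideca-5,9-dien-2-one | C[C@]1(CO1)CCC/C(C)=C/CC/C(C)=C/CCC(C)=O | intermediate
12 | 18-hydroxy-8α,13-epoxy-14,15-dinorlabd-12-ene (18-hydroxysclareol oxide; 4α-CH2OH, 5α-H, 10β-CH3, 9α-H, 8α-O) | OC[C@]1(C)CCC[C@]2(C)[C@H]3CC=C(C)O[C@]3(C)CC[C@@H]12 | intermediate (not isolated)
13 | 8α,18-dihydroxy-14,15-dinorlabdan-13-one, 4-[(1R,2R,4aR,5R,8aS)-2-hydroxy-5-(hydroxymethyl)-2,5,8a-trimethyldecahydronaphthalen-1-yl]butan-2-one | OC[C@]1(C)CCC[C@]2(C)[C@@H](CCC(C)=O)[C@](C)(O)CC[C@@H]12 | intermediate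
14 | triethyl phosphonoacetate | CCOC(=O)CP(=O)(OCC)OCC | starting material
15 | ethyl (13E)-8α,18-dihydroxylabd-13-en-15-oate | OC[C@]1(C)CCC[C@]2(C)[C@@H](CC/C(C)=C/C(=O)OCC)[C@](C)(O)CC[C@@H]12 | intermediate (not isolated)
16 | (13E)-8α,18-dihydroxylabd-13-en-15-oic acid | OC[C@]1(C)CCC[C@]2(C)[C@@H](CC/C(C)=C/C(=O)O)[C@](C)(O)CC[C@@H]12 | intermediate
17 | acetic anhydride | CC(=O)OC(C)=O | starting material
18 | (13E)-18-acetoxy-8α-hydroxylabd-13-en-15-oic acid, (2E)-5-[(1R,2R,4aR,5R,8aS)-5-(acetoxymethyl)-2-hydroxy-2,5,8a-trimethyldecahydronaphthalen-1-yl]-3-methylpent-2-enoic acid | CC(=O)OC[C@]1(C)CCC[C@]2(C)[C@@H](CC/C(C)=C/C(=O)O)[C@](C)(O)CC[C@@H]12 | target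

## Step count and risk

Total step count: 10. Longest linear sequence: 10 steps (1 → 18).

Most likely to fail, in this order: step 8, step 3, step 9.

**Step 8.** The 2,2-disubstituted epoxide may rearrange to the aldehyde by hydride shift, may open through a free tertiary cation (loss of enantiopurity at C4), or may close through the chair that puts the CH2O arm axial. The Lewis-acid-bound ketone may also fail to trap the C8 cation, which would give alkene mixtures. The fallback leaves the route at compound 7 and returns at compound 13, and it still builds rings A and B in one cascade. The primary hydroxyl of 7 is silylated (t-BuMe2SiCl, imidazole, DMF) to the epoxy silyl ether F7. Its conventional trisubstituted 2,3-epoxide is cyclised with MeAlCl2 in CH2Cl2 at −94 °C to the silyloxy tricyclic enol ether F8, and the same aqueous acid work-up gives the 3β,8α-dihydroxy ketone F9. Here the quaternary oxirane carbon is again inverted and the E-CH2OSi arm ends equatorial, so C4 has the configuration of 13. The extra secondary 3-hydroxyl is then removed by Barton–McCombie deoxygenation: 1,1'-thiocarbonyldiimidazole gives the 3-O-imidazolylthiocarbonyl ester F10, and Bu3SnH with AIBN in toluene at 100 °C gives the 18-silyl ether F11. Bu4NF in THF frees 13.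

**Step 3.** SeO2 may attack the internal alkenes or over-oxidise, and yields near 40–50% are normal. The fallback leaves the route at compound 5 and returns at compound 8; it builds the E-allylic alcohol by olefination instead of C–H oxidation. N-Bromosuccinimide in aqueous THF at 0 °C gives the terminal bromohydrin F1, and K2CO3 in MeOH closes it to the racemic terminal epoxide F2. H5IO6 in THF/Et2O cleaves F2 to the keto aldehyde F3. The stabilised ylide Ph3P=C(CH3)CO2Et in CH2Cl2 reacts only with the aldehyde and gives the E-configured keto enoate F4. iBu2AlH in CH2Cl2 at −78 °C reduces ester and ketone to the allylic diol F5. Sharpless epoxidation as in step 4 gives the (2S,3S)-epoxy diol F6, and LiAlH4 as in step 5 gives 8.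

**Step 9.** The E/Z ratio may be poor, and the C8 alkoxide may add to the new enoate (oxa-Michael closure to an 8,13-ether). The fallback leaves the route at compound 13 and returns at compound 15, obtained as the pure E-isomer; 15 is then saponified as in the second half of step 9. Both hydroxyls are silylated (Et3SiOTf, 2,6-lutidine, CH2Cl2) to the bis-silyl ether ketone F12. The kinetic enolate (LiN(iPr)2, THF, −78 °C) is trapped with ClP(O)(OEt)2 as the enol phosphate F13, and more LiN(iPr)2 eliminates it to the terminal alkyne F14. Negishi zirconium-catalysed methylalumination (Me3Al, Cp2ZrCl2, CH2Cl2) followed by ClCO2Et gives the bis-silyl E-enoate F15; syn carbometalation fixes the E geometry, the new methyl becomes C16 and the former methyl carbon becomes C14. Bu4NF removes both silyl groups and gives 15.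

## Further compounds

F1 | step 3 | (5E,9E)-13-bromo-14-hydroxy-6,10,14-trimethylpentadeca-5,9-dien-2-one (racemic) | CC(C)(O)C(Br)CC/C(C)=C/CC/C(C)=C/CCC(C)=O
F2 | step 3 | (5E,9E)-12-(3,3-dimethyloxiran-2-yl)-6,10-dimethyldodeca-5,9-dien-2-one (racemic) | CC1(C)OC1CC/C(C)=C/CC/C(C)=C/CCC(C)=O
F3 | step 3 | (4E,8E)-4,8-dimethyl-12-oxotrideca-4,8-dienal | O=CCC/C(C)=C/CC/C(C)=C/CCC(C)=O
F4 | step 3 | ethyl (2E,6E,10E)-2,6,10-trimethyl-14-oxopentadeca-2,6,10-trienoate | CCOC(=O)/C(C)=C/CC/C(C)=C/CC/C(C)=C/CCC(C)=O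
F5 | step 3 | (2E,6E,10E)-2,6,10-trimethylpentadeca-2,6,10-triene-1,14-diol (C14 epimers) | OC/C(C)=C/CC/C(C)=C/CC/C(C)=C/CCC(C)O
F6 | step 3 | (5E,9E)-12-[(2S,3S)-3-(hydroxymethyl)-3-methyloxiran-2-yl]-6,10-dimethyldodeca-5,9-dien-2-ol (C2 epimers) | OC[C@]1(C)O[C@H]1CC/C(C)=C/CC/C(C)=C/CCC(C)O
F7 | step 8 | tert-butyldimethylsilyl ether of 7 | CC(C)(C)[Si](C)(C)OC[C@]1(C)O[C@H]1CC/C(C)=C/CC/C(C)=C/CCC(C)=O
F8 | step 8 | 18-(tert-butyldimethylsilyloxy)-8α,13-epoxy-14,15-dinorlabd-12-en-3β-ol | CC(C)(C)[Si](C)(C)OC[C@]1(C)[C@@H](O)CC[C@]2(C)[C@H]3CC=C(C)O[C@]3(C)CC[C@@H]12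
F9 | step 8 | 18-(tert-butyldimethylsilyloxy)-3β,8α-dihydroxy-14,15-dinorlabdan-13-one | CC(C)(C)[Si](C)(C)OC[C@]1(C)[C@@H](O)CC[C@]2(C)[C@@H](CCC(C)=O)[C@](C)(O)CC[C@@H]12
F10 | step 8 | 3-O-(imidazol-1-ylcarbonothioyl) derivative of F9 | CC(C)(C)[Si](C)(C)OC[C@]1(C)[C@@H](OC(=S)n3ccnc3)CC[C@]2(C)[C@@H](CCC(C)=O)[C@](C)(O)CC[C@@H]12
F11 | step 8 | 18-(tert-butyldimethylsilyloxy)-8α-hydroxy-14,15-dinorlabdan-13-one | CC(C)(C)[Si](C)(C)OC[C@]1(C)CCC[C@]2(C)[C@@H](CCC(C)=O)[C@](C)(O)CC[C@@H]12
F12 | step 9 | 8α,18-bis(triethylsilyloxy)-14,15-dinorlabdan-13-one | CC[Si](CC)(CC)OC[C@]1(C)CCC[C@]2(C)[C@@H](CCC(C)=O)[C@](C)(O[Si](CC)(CC)CC)CC[C@@H]12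
F13 | step 9 | diethyl enol phosphate of F12 (terminal CH2=C(OP) isomer) | CC[Si](CC)(CC)OC[C@]1(C)CCC[C@]2(C)[C@@H](CCC(=C)OP(=O)(OCC)OCC)[C@](C)(O[Si](CC)(CC)CC)CC[C@@H]12
F14 | step 9 | terminal alkyne, 4-[8α,18-bis(triethylsilyloxy) decalin core]but-1-yne | CC[Si](CC)(CC)OC[C@]1(C)CCC[C@]2(C)[C@@H](CCC#C)[C@](C)(O[Si](CC)(CC)CC)CC[C@@H]12
F15 | step 9 | ethyl (13E)-8α,18-bis(triethylsilyloxy)labd-13-en-15-oate | CC[Si](CC)(CC)OC[C@]1(C)CCC[C@]2(C)[C@@H](CC/C(C)=C/C(=O)OCC)[C@](C)(O[Si](CC)(CC)CC)CC[C@@H]12
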